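**Strategy.** The target is cut at the stilbene and at the two C3–aryl bonds, which leaves two 2-aryl-2,3-dihydrobenzofuran-3-carboxylic acids to be joined and arylated by decarboxylative coupling. The route rests on making the unit 2 acid by photochemical Wolff contraction of a 3-diazoflavanone: one irradiation forms C3'–C3a', closes the dihydrofuran ring and turns the carbonyl carbon into the C3' ester, with C2' untouched. It exploits that ring O1'–C2'–C3'–C3a'–C7a' of unit 2, with the catechol on C2' and the C4'-oxygenated arene, is the pyranone ring of an eriodictyol ether less its C4. The precursor is the 3-diazo derivative of 7-O-benzyl-5,3',4'-tri-O-methyl-(2S)-eriodictyol.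

Key step: step 6

**Remarks on the chemistry**
- Numbering: unprimed locants are unit 1 (the stilbene-bearing dihydrobenzofuran), primed locants are unit 2. The target is (2R,3R,2'S,3'S), with both rings trans.
- Correction: in the target only C4' of unit 2 keeps an oxygen. C6' carries C3 of unit 1, so the flavanone 7-oxygen is only a handle (benzyl ether, then triflate, then boronic acid).
- Correction: the 3-oximes and 3-diazoketones keep the C2 geometry of their flavanone, but the CIP label switches (2S to 2R for unit 2, 2R to 2S for unit 1) because C3 then outranks the aryl group.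
- Both flavanones are made by catalytic asymmetric arylation of one chromone. No base-mediated O-alkylation is run on a flavanone, where opening to the chalcone would racemise C2, and the 2R series needs no resolution. If the facial sense of the ligand proves opposite, the two ligands are exchanged between steps 3 and 12.
- The methyl ethers are cleaved before the stilbene exists, because a Lewis acid acting on a stilbene next to a dihydrobenzofuran risks Friedel–Crafts cyclisation. The phenols then travel as acetates.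
- Assumption: 5,7-dihydroxychromone and both enantiomers of t-BuPyOx (4-tert-butyl-2-(pyridin-2-yl)-4,5-dihydrooxazole) are purchased.

**Route**

Step 1
Reactants: 1 5,7-dihydroxychromone; 2 benzyl bromide
Product: 3 7-benzyloxy-5-hydroxychromone
Conditions: K2CO3 (1.1 equiv), acetone, reflux
Reagents that add atoms: benzyl bromide BrCc1ccccc1
Why: Williamson etherification in which the 5-OH, hydrogen-bonded to the carbonyl, stays untouched, so one equivalent of halide should alkylate only the 7-OH.

Step 2
Reactants: 3 7-benzyloxy-5-hydroxychromone; 4 iodomethane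
Product: 5 7-benzyloxy-5-methoxychromone
Conditions: K2CO3, DMF, 50 °C
Reagents that add atoms: iodomethane CI
Why: Williamson etherification of the chelated 5-OH under more forcing conditions, done on the achiral chromone where no stereocentre can be lost.

Step 3
Reactants: 5 7-benzyloxy-5-methoxychromone; 6 3,4-dimethoxyphenylboronic acid
Product: 7 (2S)-7-benzyloxy-2-(3,4-dimethoxyphenyl)-5-methoxychroman-4-one
Conditions: Pd(OCOCF3)2 (5 mol %), (R)-t-BuPyOx (6 mol %), NH4PF6, H2O (5 equiv), ClCH2CH2Cl, 60 °C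
Reagents that add atoms: 3,4-dimethoxyphenylboronic acid COc1ccc(cc1OC)B(O)O
Why: Palladium-catalysed asymmetric conjugate addition of an arylboronic acid to a chromone (aryl–palladium adds to C2, water protonates the palladium enolate), in which the pyridine–oxazoline ligand fixes the face of attack and so sets C2 as S under base-free conditions.

Step 4
Reactants: 7 (2S)-7-benzyloxy-2-(3,4-dimethoxyphenyl)-5-methoxychroman-4-one; 8 isoamyl nitrite
Product: 9 7-benzyloxy-2-(3,4-dimethoxyphenyl)-3-hydroxyimino-5-methoxychroman-4-one (C2 as in 7, CIP label 2R; oxime geometry not defined)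
Conditions: i-AmONO, HCl (4 M in dioxane), THF, 0 °C
Reagents that add atoms: isoamyl nitrite CC(C)CCON=O
Why: Acid-catalysed α-oximation of the ketone through its enol (the first stage of the Kostanecki flavonol synthesis) forms no enolate, so the ring cannot open by β-elimination and C2 should be kept.

Step 5
Reactants: 9 7-benzyloxy-2-(3,4-dimethoxyphenyl)-3-hydroxyimino-5-methoxychroman-4-one; 10 ammonia
Product: 11 7-benzyloxy-3-diazo-2-(3,4-dimethoxyphenyl)-5-methoxychroman-4-one (C2 as in 7, CIP label 2R)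
Conditions: aq. NH3, NaOCl, NaOH, THF/H2O, 0 °C
Reagents that add atoms: ammonia N (delivered as chloramine NCl, formed in the flask with NaOCl)
Why: Forster reaction, in which the oximate is N-aminated by chloramine and loses water to give the α-diazoketone; C3 bears no hydrogen, so the basic medium has no enolate route to the chalcone.

Step 6
Reactants: 11 7-benzyloxy-3-diazo-2-(3,4-dimethoxyphenyl)-5-methoxychroman-4-one; 12 methanol
Product: 15 methyl (2S,3S)-6-benzyloxy-2-(3,4-dimethoxyphenyl)-4-methoxy-2,3-dihydrobenzofuran-3-carboxylate, via ketene 13 (not isolated), via cis ester 14 (not isolated)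
Conditions: hν (365 nm), degassed MeOH/THF, 20 °C; then DBU (0.2 equiv), 20 °C
Reagents that add atoms: methanol CO
Why: Direct excitation of the diazoketone, held s-Z by the pyranone ring, should expel N2 in concert with a 1,2-shift of arene carbon C4a (C3a' of unit 2) from the carbonyl carbon to C3, so the C3'–C3a' bond forms as the old acyl–arene bond breaks and a ketene, not a free carbene, results. The closest known reaction type is the photochemical Wolff ring contraction of cyclic 2-diazoketones such as 2-diazo-1-indanone and 3-diazochroman-4-ones. The dihydrofuran ring is closed by this six-to-five contraction and not by a cyclisation: the carbonyl carbon leaves the ring as the ketene carbon on C3' and is trapped by methanol as the ester. C2' takes no part and keeps the configuration set in step 3, while the new C3' centre arises by unselective protonation of the ester enol and is then driven to trans by DBU equilibration under control of the C2' aryl group. The step needs aryl migration to win over the 1,2-hydride shift from C2 (flavone) and over O–H insertion, which the locked geometry, the electron-rich migrating arene and sensitiser-free long-wave irradiation at room temperature should secure. Reopening of the ring from the ester enolate would be a reverse 5-endo-trig process, so the base should not endanger C2'.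

Step 7
Reactants: 15 methyl (2S,3S)-6-benzyloxy-2-(3,4-dimethoxyphenyl)-4-methoxy-2,3-dihydrobenzofuran-3-carboxylate; 16 lithium hydroxide
Product: 17 (2S,3S)-6-benzyloxy-2-(3,4-dimethoxyphenyl)-4-methoxy-2,3-dihydrobenzofuran-3-carboxylic acid
Conditions: LiOH, THF/MeOH/H2O, 40 °C; then 1 M HCl
Reagents that add atoms: lithium hydroxide [Li+].[OH-]
Why: Saponification of the methyl ester, where any epimerisation at C3' is harmless because that centre is erased in step 8.

Step 8
Reactants: 17 (2S,3S)-6-benzyloxy-2-(3,4-dimethoxyphenyl)-4-methoxy-2,3-dihydrobenzofuran-3-carboxylic acid; 18 N-hydroxytetrachlorophthalimide; 19 3,5-dimethoxyphenylboronic acid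
Product: 21 (2S,3S)-6-benzyloxy-2-(3,4-dimethoxyphenyl)-3-(3,5-dimethoxyphenyl)-4-methoxy-2,3-dihydrobenzofuran, via tetrachlorophthalimidoyl ester 20 (not isolated)
Conditions: 18, DIC, DMAP (cat.), CH2Cl2, 20 °C; evaporate; then 19 (3 equiv), NiCl2·6H2O (20 mol %), bathophenanthroline, Et3N, 1,4-dioxane/DMF, 75 °C
Reagents that add atoms: 3,5-dimethoxyphenylboronic acid COc1cc(cc(OC)c1)B(O)O; N-hydroxytetrachlorophthalimide ON1C(=O)c2c(Cl)c(Cl)c(Cl)c(Cl)c2C1=O (its atoms stay only in intermediate 20)
Why: Nickel-catalysed decarboxylative Suzuki-type coupling of a redox-active ester, in which single-electron reduction releases CO2 and a benzylic C3' radical that aryl–nickel should capture on the face away from the C2' aryl group, so reductive elimination sets C3' trans (3'S).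

Step 9
Reactants: 21 (2S,3S)-6-benzyloxy-2-(3,4-dimethoxyphenyl)-3-(3,5-dimethoxyphenyl)-4-methoxy-2,3-dihydrobenzofuran
Product: 22 (2S,3S)-2-(3,4-dimethoxyphenyl)-3-(3,5-dimethoxyphenyl)-4-methoxy-2,3-dihydrobenzofuran-6-ol
Conditions: H2 (1 atm), Pd/C, EtOAc/MeOH, 20 °C
Reagents that add atoms: none
Why: Hydrogenolysis of the single aryl benzyl ether, mild enough that the hindered secondary C2'–O1' ring bond should survive.

Step 10
Reactants: 22 (2S,3S)-2-(3,4-dimethoxyphenyl)-3-(3,5-dimethoxyphenyl)-4-methoxy-2,3-dihydrobenzofuran-6-ol; 23 N-phenylbis(trifluoromethanesulfonimide)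
Product: 24 (2S,3S)-2-(3,4-dimethoxyphenyl)-3-(3,5-dimethoxyphenyl)-4-methoxy-2,3-dihydrobenzofuran-6-yl trifluoromethanesulfonate
Conditions: PhNTf2, Et3N, DMAP (cat.), CH2Cl2, 20 °C
Reagents that add atoms: N-phenylbis(trifluoromethanesulfonimide) FC(F)(F)S(=O)(=O)N(c1ccccc1)S(=O)(=O)C(F)(F)F
Why: O-sulfonylation of the only free phenol by a mild triflyl donor.

Step 11
Reactants: 24 (2S,3S)-2-(3,4-dimethoxyphenyl)-3-(3,5-dimethoxyphenyl)-4-methoxy-2,3-dihydrobenzofuran-6-yl trifluoromethanesulfonate; 25 tetrahydroxydiboron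
Product: 26 [(2S,3S)-2-(3,4-dimethoxyphenyl)-3-(3,5-dimethoxyphenyl)-4-methoxy-2,3-dihydrobenzofuran-6-yl]boronic acid
Conditions: B2(OH)4, Pd(OAc)2 (5 mol %), XPhos, KOAc, EtOH, 80 °C
Reagents that add atoms: tetrahydroxydiboron OB(O)B(O)O
Why: Palladium-catalysed Miyaura-type borylation of an aryl triflate, which with tetrahydroxydiboron gives the free boronic acid that step 16 needs.

Step 12
Reactants: 5 7-benzyloxy-5-methoxychromone; 27 4-methoxyphenylboronic acid
Product: 28 (2R)-7-benzyloxy-5-methoxy-2-(4-methoxyphenyl)chroman-4-one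
Conditions: Pd(OCOCF3)2 (5 mol %), (S)-t-BuPyOx (6 mol %), NH4PF6, H2O (5 equiv), ClCH2CH2Cl, 60 °C
Reagents that add atoms: 4-methoxyphenylboronic acid COc1ccc(cc1)B(O)O
Why: The same palladium-catalysed asymmetric conjugate addition as in step 3, where the antipodal ligand should deliver the aryl group to the other face and set C2 as R.

Step 13
Reactants: 28 (2R)-7-benzyloxy-5-methoxy-2-(4-methoxyphenyl)chroman-4-one; 8 isoamyl nitrite
Product: 29 7-benzyloxy-3-hydroxyimino-5-methoxy-2-(4-methoxyphenyl)chroman-4-one (C2 as in 28, CIP label 2S; oxime geometry not defined)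
Conditions: i-AmONO, HCl (4 M in dioxane), THF, 0 °C
Reagents that add atoms: isoamyl nitrite CC(C)CCON=O
Why: Acid-catalysed α-oximation through the enol as in step 4, with C2 kept.

Step 14
Reactants: 29 7-benzyloxy-3-hydroxyimino-5-methoxy-2-(4-methoxyphenyl)chroman-4-one; 10 ammonia
Product: 30 7-benzyloxy-3-diazo-5-methoxy-2-(4-methoxyphenyl)chroman-4-one (C2 as in 28, CIP label 2S)
Conditions: aq. NH3, NaOCl, NaOH, THF/H2O, 0 °C
Reagents that add atoms: ammonia N (delivered as chloramine NCl, formed in the flask with NaOCl)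
Why: Forster reaction as in step 5.

Step 15
Reactants: 30 7-benzyloxy-3-diazo-5-methoxy-2-(4-methoxyphenyl)chroman-4-one; 31 water
Product: 33 (2R)-6-benzyloxy-4-methoxy-2-(4-methoxyphenyl)-2,3-dihydrobenzofuran-3-carboxylic acid (both C3 epimers), via ketene 32 (not isolated)
Conditions: hν (365 nm), degassed THF/H2O (4:1), 20 °C
Reagents that add atoms: water O
Why: Photochemical Wolff ring contraction as in step 6 with water as the ketene trap, giving the acid directly; its C3 configuration is left open because step 16 erases it.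

Step 16
Reactants: 33 (2R)-6-benzyloxy-4-methoxy-2-(4-methoxyphenyl)-2,3-dihydrobenzofuran-3-carboxylic acid; 18 N-hydroxytetrachlorophthalimide; 26 [(2S,3S)-2-(3,4-dimethoxyphenyl)-3-(3,5-dimethoxyphenyl)-4-methoxy-2,3-dihydrobenzofuran-6-yl]boronic acid
Product: 35 core benzyl ether (2R,3R)-6-benzyloxy-3-[(2S,3S)-2-(3,4-dimethoxyphenyl)-3-(3,5-dimethoxyphenyl)-4-methoxy-2,3-dihydrobenzofuran-6-yl]-4-methoxy-2-(4-methoxyphenyl)-2,3-dihydrobenzofuran, via tetrachlorophthalimidoyl ester 34 (not isolated)
Conditions: 18, DIC, DMAP (cat.), CH2Cl2, 20 °C; evaporate; then 26 (1.5 equiv, excess recovered), NiCl2·6H2O (20 mol %), bathophenanthroline, Et3N, 1,4-dioxane/DMF, 75 °C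
Reagents that add atoms: boronic acid 26 OB(O)c1cc(OC)c2c(c1)O[C@H](c1ccc(OC)c(OC)c1)[C@H]2c1cc(OC)cc(OC)c1; N-hydroxytetrachlorophthalimide ON1C(=O)c2c(Cl)c(Cl)c(Cl)c(Cl)c2C1=O (its atoms stay only in intermediate 34)
Why: The same nickel-catalysed decarboxylative Suzuki-type coupling as in step 8 joins the two units through the unhindered C6' boronic acid, and capture of the C3 radical anti to the C2 aryl group should set C3 trans (3R).

Step 17
Reactants: 35 core benzyl ether
Product: 36 (2R,3R)-3-[(2S,3S)-2-(3,4-dimethoxyphenyl)-3-(3,5-dimethoxyphenyl)-4-methoxy-2,3-dihydrobenzofuran-6-yl]-4-methoxy-2-(4-methoxyphenyl)-2,3-dihydrobenzofuran-6-ol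
Conditions: H2 (1 atm), Pd/C, EtOAc/MeOH, 20 °C
Reagents that add atoms: none
Why: Hydrogenolysis of the last benzyl ether as in step 9, which frees the one phenol that becomes the stilbene position.

Step 18
Reactants: 36 core phenol; 23 N-phenylbis(trifluoromethanesulfonimide)
Product: 37 core triflate, the 6-trifluoromethanesulfonate of 36
Conditions: PhNTf2, Et3N, DMAP (cat.), CH2Cl2, 20 °C
Reagents that add atoms: N-phenylbis(trifluoromethanesulfonimide) FC(F)(F)S(=O)(=O)N(c1ccccc1)S(=O)(=O)C(F)(F)F
Why: O-sulfonylation of the only free phenol as in step 10.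

Step 19
Reactants: 37 core triflate; 38 acetic anhydride
Product: 40 heptaacetate triflate (2R,3R,2'S,3'S; the seven former methoxy groups as acetates), via heptaphenol triflate 39 (not isolated)
Conditions: BBr3, CH2Cl2, −78 to 20 °C; H2O quench, extract; then Ac2O, pyridine, DMAP (cat.), 20 °C
Reagents that add atoms: acetic anhydride CC(=O)OC(C)=O
Why: Lewis-acid cleavage of the seven aryl methyl ethers while no alkene is present (the aryl triflate is inert to BBr3 and a transiently opened benzylic C–O bond can only reclose to the trans ring), followed by peracetylation of the crude heptaphenol for the Heck step.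

Step 20
Reactants: 40 heptaacetate triflate; 41 4-acetoxystyrene
Product: 42 octaacetate of the target, with the (E)-4-acetoxystyryl group on C6 of unit 1
Conditions: Pd(OAc)2 (10 mol %), P(o-tol)3, LiCl, Et3N, DMF, 90 °C
Reagents that add atoms: 4-acetoxystyrene C=Cc1ccc(OC(C)=O)cc1
Why: Mizoroki–Heck reaction of the aryl triflate under chloride-assisted neutral conditions, where syn insertion at the terminal carbon and syn β-hydride elimination should give the linear E-stilbene.

Step 21
Reactants: 42 octaacetate of the target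
Product: 43 target CNP0107857.3
Conditions: NaOMe (0.5 equiv), degassed MeOH/THF, 0 °C, argon; then Amberlite IR-120 (H+ form)
Reagents that add atoms: none
Why: Zemplén-type transesterification of the eight aryl acetates under cold, oxygen-free conditions, so no acid reaches the stilbene–dihydrobenzofuran array.

**Compound list**

1 | 5,7-dihydroxychromone | O=c1ccoc2cc(O)cc(O)c12 | starting material
2 | benzyl bromide | BrCc1ccccc1 | starting material
3 | 7-benzyloxy-5-hydroxychromone | O=c1ccoc2cc(OCc3ccccc3)cc(O)c12 | intermediate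
4 | iodomethane | CI | starting material
5 | 7-benzyloxy-5-methoxychromone | COc1cc(OCc2ccccc2)cc2occc(=O)c12 | intermediate
6 | 3,4-dimethoxyphenylboronic acid | COc1ccc(cc1OC)B(O)O | starting material
7 | (2S)-7-benzyloxy-2-(3,4-dimethoxyphenyl)-5-methoxychroman-4-one (7-O-benzyl-5,3',4'-tri-O-methyl-(2S)-eriodictyol) | c1ccccc1COc1cc(OC)c2c(c1)O[C@H](c1ccc(OC)c(OC)c1)CC2=O | intermediate
8 | isoamyl nitrite | CC(C)CCON=O | starting material
9 | 3-oxime of 7 (C2 geometry of 7, CIP 2R) | c1ccccc1COc1cc(OC)c2c(c1)O[C@H](c1ccc(OC)c(OC)c1)C(=NO)C2=O | intermediate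
10 | ammonia | N | starting material
11 | 3-diazo derivative of 7 (C2 geometry of 7, CIP 2R), precursor of the key step | c1ccccc1COc1cc(OC)c2c(c1)O[C@H](c1ccc(OC)c(OC)c1)C(=[N+]=[N-])C2=O | intermediate
12 | methanol | CO | starting material
13 | ketene: 6-benzyloxy-2-(3,4-dimethoxyphenyl)-4-methoxy-3-(oxomethylidene)-2,3-dihydrobenzofuran (C2 unchanged) | c1ccccc1COc1cc(OC)c2c(c1)O[C@H](c1ccc(OC)c(OC)c1)C2=C=O | intermediate
14 | methyl (2S,3R)-6-benzyloxy-2-(3,4-dimethoxyphenyl)-4-methoxy-2,3-dihydrobenzofuran-3-carboxylate (cis) | c1ccccc1COc1cc(OC)c2c(c1)O[C@H](c1ccc(OC)c(OC)c1)[C@@H]2C(=O)OC | intermediate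
15 | methyl (2S,3S)-6-benzyloxy-2-(3,4-dimethoxyphenyl)-4-methoxy-2,3-dihydrobenzofuran-3-carboxylate (trans), product of the key step | c1ccccc1COc1cc(OC)c2c(c1)O[C@H](c1ccc(OC)c(OC)c1)[C@H]2C(=O)OC | intermediate
16 | lithium hydroxide | [Li+].[OH-] | starting material
17 | (2S,3S)-6-benzyloxy-2-(3,4-dimethoxyphenyl)-4-methoxy-2,3-dihydrobenzofuran-3-carboxylic acid | c1ccccc1COc1cc(OC)c2c(c1)O[C@H](c1ccc(OC)c(OC)c1)[C@H]2C(=O)O | intermediate
18 | N-hydroxytetrachlorophthalimide | ON1C(=O)c2c(Cl)c(Cl)c(Cl)c(Cl)c2C1=O | starting material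
19 | 3,5-dimethoxyphenylboronic acid | COc1cc(cc(OC)c1)B(O)O | starting material
20 | 4,5,6,7-tetrachloro-1,3-dioxoisoindolin-2-yl ester of 17 | c1ccccc1COc1cc(OC)c2c(c1)O[C@H](c1ccc(OC)c(OC)c1)[C@H]2C(=O)ON1C(=O)c2c(Cl)c(Cl)c(Cl)c(Cl)c2C1=O | intermediate
21 | (2S,3S)-6-benzyloxy-2-(3,4-dimethoxyphenyl)-3-(3,5-dimethoxyphenyl)-4-methoxy-2,3-dihydrobenzofuran | c1ccccc1COc1cc(OC)c2c(c1)O[C@H](c1ccc(OC)c(OC)c1)[C@H]2c1cc(OC)cc(OC)c1 | intermediate
22 | (2S,3S)-2-(3,4-dimethoxyphenyl)-3-(3,5-dimethoxyphenyl)-4-methoxy-2,3-dihydrobenzofuran-6-ol | Oc1cc(OC)c2c(c1)O[C@H](c1ccc(OC)c(OC)c1)[C@H]2c1cc(OC)cc(OC)c1 | intermediate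
23 | N-phenylbis(trifluoromethanesulfonimide) | FC(F)(F)S(=O)(=O)N(c1ccccc1)S(=O)(=O)C(F)(F)F | starting material
24 | 6-trifluoromethanesulfonate of 22 | FC(F)(F)S(=O)(=O)Oc1cc(OC)c2c(c1)O[C@H](c1ccc(OC)c(OC)c1)[C@H]2c1cc(OC)cc(OC)c1 | intermediate
25 | tetrahydroxydiboron | OB(O)B(O)O | starting material
26 | [(2S,3S)-2-(3,4-dimethoxyphenyl)-3-(3,5-dimethoxyphenyl)-4-methoxy-2,3-dihydrobenzofuran-6-yl]boronic acid | OB(O)c1cc(OC)c2c(c1)O[C@H](c1ccc(OC)c(OC)c1)[C@H]2c1cc(OC)cc(OC)c1 | intermediate
27 | 4-methoxyphenylboronic acid | COc1ccc(cc1)B(O)O | starting material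
28 | (2R)-7-benzyloxy-5-methoxy-2-(4-methoxyphenyl)chroman-4-one (7-O-benzyl-5,4'-di-O-methyl-(2R)-naringenin) | c1ccccc1COc1cc(OC)c2c(c1)O[C@@H](c1ccc(OC)cc1)CC2=O | intermediate
29 | 3-oxime of 28 (C2 geometry of 28, CIP 2S) | c1ccccc1COc1cc(OC)c2c(c1)O[C@@H](c1ccc(OC)cc1)C(=NO)C2=O | intermediate
30 | 3-diazo derivative of 28 (C2 geometry of 28, CIP 2S) | c1ccccc1COc1cc(OC)c2c(c1)O[C@@H](c1ccc(OC)cc1)C(=[N+]=[N-])C2=O | intermediate
31 | water | O | starting material
32 | ketene: 6-benzyloxy-4-methoxy-2-(4-methoxyphenyl)-3-(oxomethylidene)-2,3-dihydrobenzofuran (C2 unchanged) | c1ccccc1COc1cc(OC)c2c(c1)O[C@@H](c1ccc(OC)cc1)C2=C=O | intermediate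
33 | (2R)-6-benzyloxy-4-methoxy-2-(4-methoxyphenyl)-2,3-dihydrobenzofuran-3-carboxylic acid, mixture of C3 epimers | c1ccccc1COc1cc(OC)c2c(c1)O[C@@H](c1ccc(OC)cc1)C2C(=O)O | intermediate
34 | 4,5,6,7-tetrachloro-1,3-dioxoisoindolin-2-yl ester of 33 | c1ccccc1COc1cc(OC)c2c(c1)O[C@@H](c1ccc(OC)cc1)C2C(=O)ON1C(=O)c2c(Cl)c(Cl)c(Cl)c(Cl)c2C1=O | intermediate
35 | (2R,3R)-6-benzyloxy-3-[(2S,3S)-2-(3,4-dimethoxyphenyl)-3-(3,5-dimethoxyphenyl)-4-methoxy-2,3-dihydrobenzofuran-6-yl]-4-methoxy-2-(4-methoxyphenyl)-2,3-dihydrobenzofuran | c1ccccc1COc1cc(OC)c2c(c1)O[C@@H](c1ccc(OC)cc1)[C@@H]2c1cc(OC)c2c(c1)O[C@H](c1ccc(OC)c(OC)c1)[C@H]2c1cc(OC)cc(OC)c1 | intermediate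
36 | 6-phenol from 35 (benzyl removed) | Oc1cc(OC)c2c(c1)O[C@@H](c1ccc(OC)cc1)[C@@H]2c1cc(OC)c2c(c1)O[C@H](c1ccc(OC)c(OC)c1)[C@H]2c1cc(OC)cc(OC)c1 | intermediate
37 | 6-trifluoromethanesulfonate of 36 | FC(F)(F)S(=O)(=O)Oc1cc(OC)c2c(c1)O[C@@H](c1ccc(OC)cc1)[C@@H]2c1cc(OC)c2c(c1)O[C@H](c1ccc(OC)c(OC)c1)[C@H]2c1cc(OC)cc(OC)c1 | intermediate
38 | acetic anhydride | CC(=O)OC(C)=O | starting material
39 | heptaphenol triflate (all seven methyl ethers of 37 cleaved) | FC(F)(F)S(=O)(=O)Oc1cc(O)c2c(c1)O[C@@H](c1ccc(O)cc1)[C@@H]2c1cc(O)c2c(c1)O[C@H](c1ccc(O)c(O)c1)[C@H]2c1cc(O)cc(O)c1 | intermediate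
40 | heptaacetate of 39 | FC(F)(F)S(=O)(=O)Oc1cc(OC(C)=O)c2c(c1)O[C@@H](c1ccc(OC(C)=O)cc1)[C@@H]2c1cc(OC(C)=O)c2c(c1)O[C@H](c1ccc(OC(C)=O)c(OC(C)=O)c1)[C@H]2c1cc(OC(C)=O)cc(OC(C)=O)c1 | intermediate
41 | 4-acetoxystyrene | C=Cc1ccc(OC(C)=O)cc1 | starting material
42 | octaacetate of the target (E-stilbene) | CC(=O)Oc1ccc(/C=C/c2cc(OC(C)=O)c3c(c2)O[C@@H](c2ccc(OC(C)=O)cc2)[C@@H]3c2cc(OC(C)=O)c3c(c2)O[C@H](c2ccc(OC(C)=O)c(OC(C)=O)c2)[C@H]3c2cc(OC(C)=O)cc(OC(C)=O)c2)cc1 | intermediate
43 | CNP0107857.3, (2R,3R,2'S,3'S) | Oc1ccc(/C=C/c2cc(O)c3c(c2)O[C@@H](c2ccc(O)cc2)[C@@H]3c2cc(O)c3c(c2)O[C@H](c2ccc(O)c(O)c2)[C@H]3c2cc(O)cc(O)c2)cc1 | target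

**Step count.** Total: 21 steps. Longest linear sequence: 17 steps (steps 1–11, then 16–21); the unit 1 branch (steps 12–15) joins at step 16.

**Steps most likely to fail**

Step 6 (key step). The excited diazoketone may partly lose N2 to a free carbene, which would give the flavone by 1,2-hydride shift from C2 or an α-methoxy ketone by O–H insertion, and the electron-rich substrate may photodegrade. The fallback is an oxidative ring contraction of flavanone 7 with a hypervalent iodine reagent: PhI(OAc)2 and catalytic H2SO4 in trimethyl orthoformate at room temperature. The enol ether of 7 is iodinated at C3 anti to the C2 aryl group, and arene carbon C4a migrates to C3 as iodobenzene leaves. This should give the trans methyl ester directly with C2 retained. The fallback sets out from 7 and comes back at 15, bypassing 9 and 11, and makes no new compound.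

Step 16. Transmetalation of the large, electron-rich boronic acid 26 to nickel may be too slow, so the benzylic C3 radical dimerises, is reduced or fragments before it is captured, and an uneconomic excess of 26 may be needed. The fallback is a reductive cross-electrophile coupling. Boronic acid 26 is converted by ipso-iododeboronation (I2, K2CO3, MeCN, 80 °C) into the aryl iodide F1. Acid 33 is converted with N-hydroxyphthalimide, DIC and catalytic DMAP into the N-hydroxyphthalimide ester F2. F1 and F2 are then coupled with NiBr2(dme), 4,4'-di-tert-butyl-2,2'-bipyridine and Zn in DMA at room temperature, where the same radical is captured by an aryl–nickel species formed by oxidative addition and the trans product is again expected. The fallback sets out from 26 and 33 and comes back at 35.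

Step 5. The oxime may hydrolyse toward the 3,4-dione and flavonol, may tautomerise through the C2 hydrogen with loss of the stereocentre, or may be aminated incompletely in the two-phase medium. The fallback is a detrifluoroacetylative diazo transfer from flavanone 7. Enolisation with LiN(SiMe3)2 in THF at −78 °C and acylation with CF3CO2CH2CF3 give the 3-trifluoroacetyl ketone F3; the enolate is kept cold so that it does not open to the chalcone. F3 with MsN3, Et3N and water in MeCN at room temperature then gives the diazoketone. The fallback sets out from 7 and comes back at 11, bypassing 9.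

**Further compounds**

F0 | step 6 | none | none
F1 | step 16 | (2S,3S)-2-(3,4-dimethoxyphenyl)-3-(3,5-dimethoxyphenyl)-6-iodo-4-methoxy-2,3-dihydrobenzofuran | Ic1cc(OC)c2c(c1)O[C@H](c1ccc(OC)c(OC)c1)[C@H]2c1cc(OC)cc(OC)c1
F2 | step 16 | 1,3-dioxoisoindolin-2-yl ester of 33 (C3 epimers) | c1ccccc1COc1cc(OC)c2c(c1)O[C@@H](c1ccc(OC)cc1)C2C(=O)ON1C(=O)c2ccccc2C1=O
F3 | step 5 | (2S)-7-benzyloxy-2-(3,4-dimethoxyphenyl)-5-methoxy-3-(trifluoroacetyl)chroman-4-one (C3 undefined) | c1ccccc1COc1cc(OC)c2c(c1)O[C@H](c1ccc(OC)c(OC)c1)C(C(=O)C(F)(F)F)C2=O
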